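**Plan**

- Labels used in the discussion: indane C1 carries the 4-hydroxyphenyl ring A, C2 the dihydrobenzofuran-4-yl unit (its benzo ring is ring B), C3 the side chain C8(OH)–aryl; ring F is the benzo ring of the indane. Systematic names below number the indane the other way round.
- Retrosynthesis, in order: the C8 carbinol (from the aryl ketone), C8–aryl and C3–C8 (one-carbon homologation of a C3 ketone), then C1–C2 of the indanone. The resulting hydroxy ketone is cut at CH2–CO (benzylic Grignard reagent + 3-arylphthalide), the phthalide at aryl–CH, and the dihydrobenzofuran at C2'–C3' (carbene C–H insertion).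
- Enabling feature: C1 is benzylic to ring A and para to its hydroxyl group, so it can be the exocyclic carbon of a p-quinone methide. C2 is benzylic to ring B and α to C3, so with C3 as a ketone it is an enol carbon that reaches C1 across ring F.
- Forward order: dihydrofuran ring (steps 1–9), phthalide (10–11), union and unmasking (12–13), five-membered carbocycle (14), then C3 elaboration, demethylation and reduction (15–22).
- Stereochemistry: C3' from the chiral dirhodium catalyst, C2' by acid equilibration to trans; C1 from the chiral phosphoric acid; C2 and C3 by equilibration next to carbonyl groups (all-trans); C8 from the ruthenium transfer-hydrogenation catalyst.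

Key step: step 14

Abbreviation: DBF = (2R,3R)-3-(3,5-dimethoxyphenyl)-6-methoxy-2-(4-methoxyphenyl)-2,3-dihydro-1-benzofuran-4-yl.

Remark 1: compounds 24 and 25 are drawn as open hydroxy ketones; each should exist largely as its cyclic hemiketal (a 1-hydroxy-1,3-dihydro-2-benzofuran), which opens to the same quinone methide under acid, and both carbinol epimers are used.

Remark 2: the sense of induction of Rh2(R-PTAD)4 (step 6) is assumed as drawn; if it favours the other configuration, its mirror-image form is used. In step 14, whichever enantiomer of TRIP gives 27 is meant.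

**Route**

Step 1
Reactants: 1 2-bromo-4,6-dimethoxybenzaldehyde
Product: 2 2-bromo-6-hydroxy-4-methoxybenzaldehyde
Conditions: BCl3 (1.2 equiv), CH2Cl2, −78 → 0 °C; aq. work-up
Reagents that add atoms: none
Why: Chelation-controlled Lewis acid demethylation, in which BCl3 binds between the formyl oxygen and the ortho methoxy group and cleaves only that ether, leaving the para methoxy group and the aryl bromide untouched.

Step 2
Reactants: 2 2-bromo-6-hydroxy-4-methoxybenzaldehyde; 3 4-methoxybenzyl chloride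
Product: 4 2-bromo-4-methoxy-6-[(4-methoxyphenyl)methoxy]benzaldehyde
Conditions: K2CO3, DMF, 60 °C
Reagents that add atoms: none
Why: Williamson ether synthesis on the phenoxide; the 4-methoxybenzyl group is not a protecting group here but supplies C2' and the 2-aryl ring of the future dihydrobenzofuran.

Step 3
Reactants: 4 2-bromo-4-methoxy-6-[(4-methoxyphenyl)methoxy]benzaldehyde; 5 1-bromo-3,5-dimethoxybenzene
Product: 7 rac-{2-bromo-4-methoxy-6-[(4-methoxyphenyl)methoxy]phenyl}(3,5-dimethoxyphenyl)methanol, via 3,5-dimethoxyphenylmagnesium bromide 6 (not isolated)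
Conditions: 5, Mg, THF, 40 °C; then 4, THF, 0 °C; aq. NH4Cl
Reagents that add atoms: none
Why: Grignard addition to the aldehyde, which outpaces any exchange at the aryl bromide of 4 at 0 °C; the carbinol centre forms as a racemate and is removed in step 4.

Step 4
Reactants: 7 rac-diaryl carbinol
Product: 8 {2-bromo-4-methoxy-6-[(4-methoxyphenyl)methoxy]phenyl}(3,5-dimethoxyphenyl)methanone
Conditions: Dess–Martin periodinane, CH2Cl2, rt
Reagents that add atoms: none
Why: Dess–Martin oxidation of a diaryl carbinol to the benzophenone under neutral conditions that leave the benzyl ether and the bromide intact.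

Step 5
Reactants: 8 diaryl ketone
Product: 9 hydrazone of ketone 8 (E/Z mixture)
Conditions: N2H4·H2O (excess), AcOH (cat.), n-BuOH, 100 °C
Reagents that add atoms: hydrazine hydrate, NN.O
Why: Hydrazone formation by condensation with a large excess of hydrazine, heated because the carbonyl group is flanked by two ortho substituents, the excess suppressing azine formation.

Step 6
Reactants: 9 hydrazone
Product: 11 (2S,3R)-4-bromo-3-(3,5-dimethoxyphenyl)-6-methoxy-2-(4-methoxyphenyl)-2,3-dihydro-1-benzofuran (2,3-cis), via diazo compound 10 (not isolated)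
Conditions: MnO2, CH2Cl2, 0 °C, filtration; then Rh2(R-PTAD)4 (1 mol %; PTAD = N-phthaloyl-(1-adamantyl)glycinate), CH2Cl2, 0 °C → rt
Reagents that add atoms: none
Why: Dehydrogenation of the hydrazone to the diaryldiazomethane 10 followed by dirhodium-catalysed intramolecular 1,5 C–H insertion of the donor/donor carbene into the ether-activated benzylic C–H bond closes the dihydrofuran ring; the chiral carboxylate ligands set C3' (3R) and the concerted insertion places the two aryl groups cis (2S).

Step 7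
Reactants: 11 cis-dihydrobenzofuran
Product: 12 (2R,3R)-4-bromo-3-(3,5-dimethoxyphenyl)-6-methoxy-2-(4-methoxyphenyl)-2,3-dihydro-1-benzofuran (2,3-trans; DBF–Br)
Conditions: CF3CO2H (2 equiv), CH2Cl2, 0 °C → rt
Reagents that add atoms: none
Why: Acid-mediated epimerisation, in which reversible heterolysis of the O–C2' bond to the 4-methoxybenzylic cation and reclosure on the phenol oxygen moves C2' to the thermodynamically preferred trans arrangement (2R) while C3', which is not involved, keeps its configuration.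

Step 8
Reactants: 12 DBF–Br
Product: 15 DBF–CH2OH [(2R,3R)-configured (dihydrobenzofuran-4-yl)methanol], via aryllithium 13 (not isolated), via aldehyde 14 (not isolated)
Conditions: n-BuLi, THF, −78 °C; DMF, −78 → 0 °C; then MeOH, NaBH4, 0 °C; aq. work-up
Reagents that add atoms: N,N-dimethylformamide, CN(C)C=O
Why: Bromine–lithium exchange (faster at −78 °C than deprotonation of the benzylic C–H bonds), formylation of aryllithium 13 with DMF and borohydride reduction of aldehyde 14 in the same flask; no stereocentre is touched.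

Step 9
Reactants: 15 DBF–CH2OH
Product: 16 DBF–CH2Cl [(2R,3R)-4-(chloromethyl)-3-(3,5-dimethoxyphenyl)-6-methoxy-2-(4-methoxyphenyl)-2,3-dihydro-1-benzofuran]
Conditions: PPh3, N-chlorosuccinimide, CH2Cl2, 0 °C → rt
Reagents that add atoms: N-chlorosuccinimide, O=C1CCC(=O)N1Cl
Why: Appel-type chlorination of the benzylic alcohol under neutral conditions, chosen so that no acid is present that could ionise the O–C2' bond.

Step 10
Reactants: 17 2-bromo-3,5-dimethoxybenzaldehyde
Product: 18 2-bromo-3,5-dimethoxybenzoic acid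
Conditions: NaClO2, NaH2PO4, 2-methyl-2-butene, t-BuOH/H2O, rt
Reagents that add atoms: sodium chlorite NaClO2, [Na+].[O-]Cl=O
Why: Pinnick oxidation of the aldehyde to the acid, with 2-methyl-2-butene scavenging hypochlorous acid so that the electron-rich ring is not chlorinated.

Step 11
Reactants: 18 2-bromo-3,5-dimethoxybenzoic acid; 19 4-[(tert-butyldimethylsilyl)oxy]benzaldehyde
Product: 22 rac-3-{4-[(tert-butyldimethylsilyl)oxy]phenyl}-4,6-dimethoxy-2-benzofuran-1(3H)-one, via dilithiated benzoate 20 (not isolated), via hydroxy acid 21 (not isolated)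
Conditions: n-BuLi (2.1 equiv), THF, −78 °C; 19, −78 → 0 °C; then 1 M HCl, rt
Reagents that add atoms: none
Why: Parham-type sequence in which the first equivalent of n-BuLi forms the carboxylate, the second exchanges the bromide, the ortho-lithiated benzoate 20 adds to aldehyde 19 and acidification lactonises hydroxy acid 21 to the phthalide; the new centre is racemic, which is immaterial because it becomes trigonal in step 14.

Step 12
Reactants: 16 DBF–CH2Cl; 22 rac-3-aryl-4,6-dimethoxyphthalide
Product: 24 2-DBF-1-{2-[hydroxy(4-{[tert-butyl(dimethyl)silyl]oxy}phenyl)methyl]-3,5-dimethoxyphenyl}ethan-1-one (both carbinol epimers; in equilibrium with its cyclic hemiketal), via benzylic Grignard reagent 23 (not isolated)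
Conditions: 16, Mg, LiCl, THF, 0 °C → rt; then 22, THF, −78 → −30 °C; aq. NH4Cl
Reagents that add atoms: none
Why: Magnesium insertion into the benzylic chloride and addition of the benzylic Grignard reagent 23 to the lactone, which stops after one addition because the tetrahedral intermediate is a cyclic magnesium hemiketal that does not collapse at low temperature; the racemic carbinol carbon gives two diastereomers that are both carried on.

Step 13
Reactants: 24 silyl-protected hydroxy ketone
Product: 25 2-DBF-1-{2-[hydroxy(4-hydroxyphenyl)methyl]-3,5-dimethoxyphenyl}ethan-1-one (both carbinol epimers; in equilibrium with its cyclic hemiketal)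
Conditions: Bu4NF, AcOH, THF, 0 °C
Reagents that add atoms: none
Why: Fluoride cleavage of the aryl silyl ether, buffered with acetic acid so that no free phenoxide persists that could expel the benzylic oxygen before the chiral catalyst is present.

Step 14
Reactants: 25 hydroxy ketone
Product: 27 (2S,3S)-2-DBF-3-(4-hydroxyphenyl)-4,6-dimethoxy-2,3-dihydro-1H-inden-1-one (2,3-trans), via quinone methide 26 (not isolated)
Conditions: TRIP [3,3'-bis(2,4,6-triisopropylphenyl)-1,1'-binaphthyl-2,2'-diyl hydrogen phosphate] (10 mol %; the enantiomer that gives the 3S indanone), toluene (0.02 M), rt → 40 °C, argon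
Reagents that add atoms: none
Why: The phosphoric acid protonates the carbinol (or opens its cyclic hemiketal), water leaves and the p-quinone methide 26 of ring A forms, while the same catalyst, hydrogen-bonded to the quinone methide oxygen, promotes enolisation of the aryl benzyl ketone; C2 of the enol then adds to the exocyclic carbon C1 in a 1,6-conjugate addition that restores the phenol. The closest known reaction type is the chiral phosphoric acid-catalysed 1,6-addition of enolisable carbonyl compounds to p-quinone methides generated in situ from 4-hydroxybenzyl alcohols. The five-membered ring closes 5-exo-trig onto the exocyclic C1=C bond (enolendo with respect to the nucleophile), which is feasible here because the enol, the arene bond of ring F and the quinone methide carbon form a pentadienyl-cation-like array that can close in the manner of a 4π electrocyclisation. C1 (3S in the indanone name) is set by the facial discrimination of the chiral phosphate, expected to be matched with the neighbouring (2R,3R)-dihydrobenzofuran, and C2 (2S) is set under thermodynamic control because the α-aryl ketone epimerises to the 2,3-trans isomer in the acidic medium. The step needs C-alkylation at C2 in preference to return to the hemiketal or dehydration to an enol ether or isobenzofuran; those paths are reversible under acid whereas C–C bond formation with rearomatisation is not, the ketone has only one enolisable position, and the weak acid ionises the 4-hydroxybenzhydryl position far more readily than the O–C2' bond of the dihydrobenzofuran.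

Step 15
Reactants: 27 phenolic indanone
Product: 28 (2S,3S)-2-DBF-4,6-dimethoxy-3-(4-methoxyphenyl)-2,3-dihydro-1H-inden-1-one
Conditions: MeI, K2CO3, acetone, rt
Reagents that add atoms: iodomethane, CI
Why: Williamson methylation of the phenol, which K2CO3 deprotonates far more readily than the α-aryl ketone, masks the phenol for the organometallic and oxidation steps and closes the path back to the quinone methide.

Step 16
Reactants: 28 indanone methyl ether
Product: 29 (2R,3S)-2-DBF-4,6-dimethoxy-3-(4-methoxyphenyl)-1-methylidene-2,3-dihydro-1H-indene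
Conditions: Cp2TiMe2, toluene, 70 °C, dark
Reagents that add atoms: dimethyltitanocene Cp2TiMe2, [CH3-].[CH3-].[Ti+4].c1cc[cH-]c1.c1cc[cH-]c1
Why: Petasis methylenation, in which the titanium methylidene formed on heating is not basic, so the enolisable α-aryl ketone is olefinated without enolate formation and the configuration at C2 is kept.

Step 17
Reactants: 29 methylidene indane
Product: 30 [(2R,3S)-2-DBF-4,6-dimethoxy-3-(4-methoxyphenyl)-2,3-dihydro-1H-inden-1-yl]methanol (mixture of C1 epimers; 1,2-cis expected to predominate)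
Conditions: BH3·THF, THF, 0 °C → rt; then NaOH, H2O2, 0 °C
Reagents that add atoms: hydrogen peroxide, OO
Why: Hydroboration–oxidation places boron on the terminal carbon (anti-Markovnikov) and gives the primary alcohol; hydrogen is delivered mainly anti to the adjacent aryl group, so the new ring centre forms mostly cis to it and as a mixture, which step 18 corrects.

Step 18
Reactants: 30 primary alcohol
Product: 32 (1S,2R,3S)-2-DBF-4,6-dimethoxy-3-(4-methoxyphenyl)-2,3-dihydro-1H-indene-1-carbaldehyde (all-trans), via aldehyde epimer mixture 31 (not isolated)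
Conditions: Dess–Martin periodinane, CH2Cl2, rt; then DBU, rt
Reagents that add atoms: none
Why: Dess–Martin oxidation to aldehyde 31 followed by DBU-mediated enolisation equilibrates the formyl-bearing centre, which is benzylic and α to the carbonyl group, to the all-trans isomer (1S) under thermodynamic control.

Step 19
Reactants: 32 all-trans aldehyde; 33 4-methoxyphenylmagnesium bromide (commercial THF solution)
Product: 34 [(1S,2R,3S)-2-DBF-4,6-dimethoxy-3-(4-methoxyphenyl)-2,3-dihydro-1H-inden-1-yl](4-methoxyphenyl)methanol (both carbinol epimers)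
Conditions: THF, −78 → 0 °C; aq. NH4Cl
Reagents that add atoms: none
Why: Grignard addition to the aldehyde at low temperature; both carbinol epimers form and both are oxidised in step 20.

Step 20
Reactants: 34 secondary alcohol
Product: 35 [(1S,2R,3S)-2-DBF-4,6-dimethoxy-3-(4-methoxyphenyl)-2,3-dihydro-1H-inden-1-yl](4-methoxyphenyl)methanone
Conditions: Dess–Martin periodinane, CH2Cl2, rt
Reagents that add atoms: none
Why: Dess–Martin oxidation of the benzylic alcohol to the aryl ketone; the adjacent ring centre remains trans, which is its thermodynamic arrangement.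

Step 21
Reactants: 35 octamethyl ether ketone
Product: 36 {(1S,2R,3S)-2-[(2R,3R)-3-(3,5-dihydroxyphenyl)-6-hydroxy-2-(4-hydroxyphenyl)-2,3-dihydro-1-benzofuran-4-yl]-4,6-dihydroxy-3-(4-hydroxyphenyl)-2,3-dihydro-1H-inden-1-yl}(4-hydroxyphenyl)methanone
Conditions: BBr3 (excess), CH2Cl2, −78 °C → rt; then H2O
Reagents that add atoms: none
Why: Lewis acid cleavage of the eight aryl methyl ethers with BBr3, carried out at the ketone oxidation level because a 4-oxybenzylic carbinol would ionise under these conditions; the trans dihydrobenzofuran is the thermodynamic isomer, so reversible ionisation at its C2' is harmless.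

Step 22
Reactants: 36 octaphenol ketone
Product: 37 (1S,2R,3S)-2-[(2R,3R)-3-(3,5-dihydroxyphenyl)-6-hydroxy-2-(4-hydroxyphenyl)-2,3-dihydro-1-benzofuran-4-yl]-1-[(S)-hydroxy(4-hydroxyphenyl)methyl]-3-(4-hydroxyphenyl)-2,3-dihydro-1H-indene-4,6-diol (CNP0175860.1)
Conditions: RuCl[(S,S)-TsDPEN](p-cymene) (5 mol %), HCO2H/Et3N (5:2), DMF, 40 °C
Reagents that add atoms: none
Why: Noyori asymmetric transfer hydrogenation, in which the (S,S)-diamine ruthenium hydride delivers hydride to the face of the aryl ketone that gives the (S)-carbinol, the formic acid medium tolerates the free phenols and the all-trans ring configuration is retained.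

**Compound list**

1 | 2-bromo-4,6-dimethoxybenzaldehyde | COc1cc(Br)c(C=O)c(OC)c1 | starting material
2 | 2-bromo-6-hydroxy-4-methoxybenzaldehyde | COc1cc(O)c(C=O)c(Br)c1 | intermediate
3 | 4-methoxybenzyl chloride | COc1ccc(CCl)cc1 | starting material
4 | 2-bromo-4-methoxy-6-[(4-methoxyphenyl)methoxy]benzaldehyde | COc1ccc(COc2cc(OC)cc(Br)c2C=O)cc1 | intermediate
5 | 1-bromo-3,5-dimethoxybenzene | COc1cc(Br)cc(OC)c1 | starting material
6 | 3,5-dimethoxyphenylmagnesium bromide | COc1cc(OC)cc([Mg]Br)c1 | intermediate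
7 | rac-{2-bromo-4-methoxy-6-[(4-methoxyphenyl)methoxy]phenyl}(3,5-dimethoxyphenyl)methanol | COc1ccc(COc2cc(OC)cc(Br)c2C(O)c2cc(OC)cc(OC)c2)cc1 | intermediate
8 | {2-bromo-4-methoxy-6-[(4-methoxyphenyl)methoxy]phenyl}(3,5-dimethoxyphenyl)methanone | COc1ccc(COc2cc(OC)cc(Br)c2C(=O)c2cc(OC)cc(OC)c2)cc1 | intermediate
9 | hydrazone of ketone 8 (E/Z mixture) | COc1ccc(COc2cc(OC)cc(Br)c2C(=NN)c2cc(OC)cc(OC)c2)cc1 | intermediate
10 | 1-bromo-2-[diazo(3,5-dimethoxyphenyl)methyl]-5-methoxy-3-[(4-methoxyphenyl)methoxy]benzene | COc1ccc(COc2cc(OC)cc(Br)c2C(=[N+]=[N-])c2cc(OC)cc(OC)c2)cc1 | intermediate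
11 | (2S,3R)-4-bromo-3-(3,5-dimethoxyphenyl)-6-methoxy-2-(4-methoxyphenyl)-2,3-dihydro-1-benzofuran (cis) | Brc1cc(OC)cc2c1[C@@H](c1cc(OC)cc(OC)c1)[C@@H](c1ccc(OC)cc1)O2 | intermediate
12 | (2R,3R)-4-bromo-3-(3,5-dimethoxyphenyl)-6-methoxy-2-(4-methoxyphenyl)-2,3-dihydro-1-benzofuran (trans; DBF–Br) | Brc1cc(OC)cc2c1[C@@H](c1cc(OC)cc(OC)c1)[C@H](c1ccc(OC)cc1)O2 | intermediate
13 | DBF–Li, [(2R,3R)-3-(3,5-dimethoxyphenyl)-6-methoxy-2-(4-methoxyphenyl)-2,3-dihydro-1-benzofuran-4-yl]lithium | [Li]c1cc(OC)cc2c1[C@@H](c1cc(OC)cc(OC)c1)[C@H](c1ccc(OC)cc1)O2 | intermediate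
14 | DBF–CHO, (2R,3R)-3-(3,5-dimethoxyphenyl)-6-methoxy-2-(4-methoxyphenyl)-2,3-dihydro-1-benzofuran-4-carbaldehyde | O=Cc1cc(OC)cc2c1[C@@H](c1cc(OC)cc(OC)c1)[C@H](c1ccc(OC)cc1)O2 | intermediate
15 | DBF–CH2OH, [(2R,3R)-3-(3,5-dimethoxyphenyl)-6-methoxy-2-(4-methoxyphenyl)-2,3-dihydro-1-benzofuran-4-yl]methanol | OCc1cc(OC)cc2c1[C@@H](c1cc(OC)cc(OC)c1)[C@H](c1ccc(OC)cc1)O2 | intermediate
16 | DBF–CH2Cl, (2R,3R)-4-(chloromethyl)-3-(3,5-dimethoxyphenyl)-6-methoxy-2-(4-methoxyphenyl)-2,3-dihydro-1-benzofuran | ClCc1cc(OC)cc2c1[C@@H](c1cc(OC)cc(OC)c1)[C@H](c1ccc(OC)cc1)O2 | intermediate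
17 | 2-bromo-3,5-dimethoxybenzaldehyde | COc1cc(OC)c(Br)c(C=O)c1 | starting material
18 | 2-bromo-3,5-dimethoxybenzoic acid | COc1cc(OC)c(Br)c(C(=O)O)c1 | intermediate
19 | 4-[(tert-butyldimethylsilyl)oxy]benzaldehyde | CC(C)(C)[Si](C)(C)Oc1ccc(C=O)cc1 | starting material
20 | lithium 2-lithio-3,5-dimethoxybenzoate | [Li]c1c(OC)cc(OC)cc1C(=O)O[Li] | intermediate
21 | rac-2-[hydroxy(4-{[tert-butyl(dimethyl)silyl]oxy}phenyl)methyl]-3,5-dimethoxybenzoic acid | COc1cc(OC)c(C(O)c2ccc(O[Si](C)(C)C(C)(C)C)cc2)c(C(=O)O)c1 | intermediate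
22 | rac-3-{4-[(tert-butyldimethylsilyl)oxy]phenyl}-4,6-dimethoxy-2-benzofuran-1(3H)-one | COc1cc(OC)c2c(c1)C(=O)OC2c1ccc(O[Si](C)(C)C(C)(C)C)cc1 | intermediate
23 | DBF–CH2MgCl, (DBF-methyl)magnesium chloride | Cl[Mg]Cc1cc(OC)cc2c1[C@@H](c1cc(OC)cc(OC)c1)[C@H](c1ccc(OC)cc1)O2 | intermediate
24 | 2-DBF-1-{2-[hydroxy(4-{[tert-butyl(dimethyl)silyl]oxy}phenyl)methyl]-3,5-dimethoxyphenyl}ethan-1-one (both carbinol epimers) | CC(C)(C)[Si](C)(C)Oc1ccc(C(O)c2c(OC)cc(OC)cc2C(=O)Cc2cc(OC)cc3c2[C@@H](c2cc(OC)cc(OC)c2)[C@H](c2ccc(OC)cc2)O3)cc1 | intermediate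
25 | 2-DBF-1-{2-[hydroxy(4-hydroxyphenyl)methyl]-3,5-dimethoxyphenyl}ethan-1-one (both carbinol epimers) | Oc1ccc(C(O)c2c(OC)cc(OC)cc2C(=O)Cc2cc(OC)cc3c2[C@@H](c2cc(OC)cc(OC)c2)[C@H](c2ccc(OC)cc2)O3)cc1 | intermediate
26 | 4-{[2-(DBF-acetyl)-4,6-dimethoxyphenyl]methylidene}cyclohexa-2,5-dien-1-one (p-quinone methide) | O=C1C=CC(=Cc2c(OC)cc(OC)cc2C(=O)Cc2cc(OC)cc3c2[C@@H](c2cc(OC)cc(OC)c2)[C@H](c2ccc(OC)cc2)O3)C=C1 | intermediate
27 | (2S,3S)-2-DBF-3-(4-hydroxyphenyl)-4,6-dimethoxy-2,3-dihydro-1H-inden-1-one (trans) | Oc1ccc([C@H]2c3c(OC)cc(OC)cc3C(=O)[C@@H]2c2cc(OC)cc3c2[C@@H](c2cc(OC)cc(OC)c2)[C@H](c2ccc(OC)cc2)O3)cc1 | intermediate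
28 | (2S,3S)-2-DBF-4,6-dimethoxy-3-(4-methoxyphenyl)-2,3-dihydro-1H-inden-1-one | COc1ccc([C@H]2c3c(OC)cc(OC)cc3C(=O)[C@@H]2c2cc(OC)cc3c2[C@@H](c2cc(OC)cc(OC)c2)[C@H](c2ccc(OC)cc2)O3)cc1 | intermediate
29 | (2R,3S)-2-DBF-4,6-dimethoxy-3-(4-methoxyphenyl)-1-methylidene-2,3-dihydro-1H-indene | COc1ccc([C@H]2c3c(OC)cc(OC)cc3C(=C)[C@@H]2c2cc(OC)cc3c2[C@@H](c2cc(OC)cc(OC)c2)[C@H](c2ccc(OC)cc2)O3)cc1 | intermediate
30 | [(2R,3S)-2-DBF-4,6-dimethoxy-3-(4-methoxyphenyl)-2,3-dihydro-1H-inden-1-yl]methanol (C1 epimers) | COc1ccc([C@H]2c3c(OC)cc(OC)cc3C(CO)[C@@H]2c2cc(OC)cc3c2[C@@H](c2cc(OC)cc(OC)c2)[C@H](c2ccc(OC)cc2)O3)cc1 | intermediate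
31 | (2R,3S)-2-DBF-4,6-dimethoxy-3-(4-methoxyphenyl)-2,3-dihydro-1H-indene-1-carbaldehyde (C1 epimers) | COc1ccc([C@H]2c3c(OC)cc(OC)cc3C(C=O)[C@@H]2c2cc(OC)cc3c2[C@@H](c2cc(OC)cc(OC)c2)[C@H](c2ccc(OC)cc2)O3)cc1 | intermediate
32 | (1S,2R,3S)-2-DBF-4,6-dimethoxy-3-(4-methoxyphenyl)-2,3-dihydro-1H-indene-1-carbaldehyde (all-trans) | COc1ccc([C@H]2c3c(OC)cc(OC)cc3[C@@H](C=O)[C@@H]2c2cc(OC)cc3c2[C@@H](c2cc(OC)cc(OC)c2)[C@H](c2ccc(OC)cc2)O3)cc1 | intermediate
33 | 4-methoxyphenylmagnesium bromide | COc1ccc([Mg]Br)cc1 | starting material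
34 | [(1S,2R,3S)-2-DBF-4,6-dimethoxy-3-(4-methoxyphenyl)-2,3-dihydro-1H-inden-1-yl](4-methoxyphenyl)methanol (both carbinol epimers) | COc1ccc([C@H]2c3c(OC)cc(OC)cc3[C@@H](C(O)c3ccc(OC)cc3)[C@@H]2c2cc(OC)cc3c2[C@@H](c2cc(OC)cc(OC)c2)[C@H](c2ccc(OC)cc2)O3)cc1 | intermediate
35 | [(1S,2R,3S)-2-DBF-4,6-dimethoxy-3-(4-methoxyphenyl)-2,3-dihydro-1H-inden-1-yl](4-methoxyphenyl)methanone | COc1ccc([C@H]2c3c(OC)cc(OC)cc3[C@@H](C(=O)c3ccc(OC)cc3)[C@@H]2c2cc(OC)cc3c2[C@@H](c2cc(OC)cc(OC)c2)[C@H](c2ccc(OC)cc2)O3)cc1 | intermediate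
36 | {(1S,2R,3S)-2-[(2R,3R)-3-(3,5-dihydroxyphenyl)-6-hydroxy-2-(4-hydroxyphenyl)-2,3-dihydro-1-benzofuran-4-yl]-4,6-dihydroxy-3-(4-hydroxyphenyl)-2,3-dihydro-1H-inden-1-yl}(4-hydroxyphenyl)methanone | Oc1ccc([C@H]2c3c(O)cc(O)cc3[C@@H](C(=O)c3ccc(O)cc3)[C@@H]2c2cc(O)cc3c2[C@@H](c2cc(O)cc(O)c2)[C@H](c2ccc(O)cc2)O3)cc1 | intermediate
37 | (1S,2R,3S)-2-[(2R,3R)-3-(3,5-dihydroxyphenyl)-6-hydroxy-2-(4-hydroxyphenyl)-2,3-dihydro-1-benzofuran-4-yl]-1-[(S)-hydroxy(4-hydroxyphenyl)methyl]-3-(4-hydroxyphenyl)-2,3-dihydro-1H-indene-4,6-diol (CNP0175860.1) | Oc1ccc([C@H]2c3c(O)cc(O)cc3[C@@H]([C@H](O)c3ccc(O)cc3)[C@@H]2c2cc(O)cc3c2[C@@H](c2cc(O)cc(O)c2)[C@H](c2ccc(O)cc2)O3)cc1 | target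

**Summary and risks**

Total step count: 22. Longest linear sequence: 20 steps (steps 1–9, then 12–22); steps 10–11 form the second branch.

Steps most likely to fail:

1. Step 14. Loss of water from the cyclic hemiketal toward an enol ether or isobenzofuran may outrun carbon–carbon bond formation, and facial selectivity at C1 may be low if the chiral phosphate and the neighbouring dihydrobenzofuran oppose each other. The fallback sets out from silyl ether 24 and forms the same C1–C2 bond and ring by an aldol condensation instead. Dess–Martin oxidation of the open hydroxy ketone form of 24 should give the 1,2-diacylbenzene 2-DBF-1-{2-[4-(silyloxy)benzoyl]-3,5-dimethoxyphenyl}ethan-1-one F1. DBU in toluene at 60 °C should then close it by intramolecular aldol condensation to the 2,3-diarylinden-1-one F2. Copper hydride-catalysed asymmetric conjugate reduction (Cu(OAc)2, DTBM-SEGPHOS of the required handedness, (EtO)2MeSiH, t-BuOH, toluene) sets C1 under ligand control, and equilibration of C2 with DBU should give the trans indanone silyl ether F3. Desilylation of F3 with Bu4NF/AcOH comes back to the route at 27.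

2. Step 5. Condensation at a carbonyl group shielded by two ortho substituents may stall, and at the temperature needed the hydrazone nitrogen may begin to displace the ortho bromide with ring closure. The fallback sets out from aldehyde 4. I2 in aqueous NH3/THF should convert it into 2-bromo-4-methoxy-6-[(4-methoxyphenyl)methoxy]benzonitrile F4. Grignard reagent 6 (CuBr cat., THF, 60 °C) adds to the nitrile, and a quench with dry MeOH should give the N–H ketimine F5. Transimination of F5 with hydrazine hydrate in EtOH at rt, an exchange at C=N that is far easier than condensation at the hindered C=O, comes back to the route at hydrazone 9.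

3. Step 22. Hydride delivery under catalyst control may be overridden by the ring stereocentre next to the carbonyl group (mismatched double diastereoselection), and conversion may stall because the para-hydroxyl group lowers the electrophilicity of the ketone. The fallback sets out from 36 and reduces a protected, more electrophilic ketone with a borane reagent. Ac2O/pyridine should give the octaacetate ketone F6. Corey–Bakshi–Shibata reduction (the enantiomer of Me-CBS oxazaborolidine chosen for the required face, catecholborane, toluene, −40 °C) should give the (S)-carbinol octaacetate F7. Methanolysis of the aryl acetates of F7 (K2CO3, MeOH, 0 °C, argon) comes back to the route at 37.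

**Further compounds**

F1 | step 14 | 2-DBF-1-{2-[4-({tert-butyl(dimethyl)silyl}oxy)benzoyl]-3,5-dimethoxyphenyl}ethan-1-one | CC(C)(C)[Si](C)(C)Oc1ccc(C(=O)c2c(OC)cc(OC)cc2C(=O)Cc2cc(OC)cc3c2[C@@H](c2cc(OC)cc(OC)c2)[C@H](c2ccc(OC)cc2)O3)cc1
F2 | step 14 | 2-DBF-3-{4-[(tert-butyldimethylsilyl)oxy]phenyl}-4,6-dimethoxy-1H-inden-1-one | O=C1C(c3cc(OC)cc4c3[C@@H](c3cc(OC)cc(OC)c3)[C@H](c3ccc(OC)cc3)O4)=C(c3ccc(O[Si](C)(C)C(C)(C)C)cc3)c2c(OC)cc(OC)cc12
F3 | step 14 | (2S,3S)-2-DBF-3-{4-[(tert-butyldimethylsilyl)oxy]phenyl}-4,6-dimethoxy-2,3-dihydro-1H-inden-1-one | CC(C)(C)[Si](C)(C)Oc1ccc([C@H]2c3c(OC)cc(OC)cc3C(=O)[C@@H]2c2cc(OC)cc3c2[C@@H](c2cc(OC)cc(OC)c2)[C@H](c2ccc(OC)cc2)O3)cc1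
F4 | step 5 | 2-bromo-4-methoxy-6-[(4-methoxyphenyl)methoxy]benzonitrile | COc1ccc(COc2cc(OC)cc(Br)c2C#N)cc1
F5 | step 5 | 1-{2-bromo-4-methoxy-6-[(4-methoxyphenyl)methoxy]phenyl}-1-(3,5-dimethoxyphenyl)methanimine | COc1ccc(COc2cc(OC)cc(Br)c2C(=N)c2cc(OC)cc(OC)c2)cc1
F6 | step 22 | octaacetate of ketone 36 | CC(=O)Oc1ccc([C@H]2c3c(OC(C)=O)cc(OC(C)=O)cc3[C@@H](C(=O)c3ccc(OC(C)=O)cc3)[C@@H]2c2cc(OC(C)=O)cc3c2[C@@H](c2cc(OC(C)=O)cc(OC(C)=O)c2)[C@H](c2ccc(OC(C)=O)cc2)O3)cc1
F7 | step 22 | octa-O-acetyl derivative (phenolic positions) of target 37 with free (S)-carbinol | CC(=O)Oc1ccc([C@H]2c3c(OC(C)=O)cc(OC(C)=O)cc3[C@@H]([C@H](O)c3ccc(OC(C)=O)cc3)[C@@H]2c2cc(OC(C)=O)cc3c2[C@@H](c2cc(OC(C)=O)cc(OC(C)=O)c2)[C@H](c2ccc(OC(C)=O)cc2)O3)cc1
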